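(The numbers in the tables were generated by integration for substances that don't exist.)

The vessel is a closed, stirred flask with two phases: starting material and spent carrier stand in the first, salt in the second. The steps in question are these: spent carrier takes up salt and becomes fresh carrier, fresh carrier turns starting material into product and is spent again, and two spent carrier can pair as resting dimer.

| flask | starting material | salt in the second phase | spent carrier | remark | volume of the second phase over the first |
|---|---|---|---|---|---|
| grey | 0.20 M | 0.19 M | 20 mM | run made earlier |  |
| violet | 0.20 M | 0.19 M | 31 mM | run made earlier |  |
| flask | 0.20 M | 0.190 M | 14 mM |  | 0.50 |

| run | time / min | product / % |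
|---|---|---|
| grey | 0.833 | 3 |
| grey | 2.50 | 5 |
| grey | 4.00 | 13 |
| grey | 6.00 | 19 |
| grey | 10.0 | 26 |
| violet | 2.00 | 8 |
| violet | 4.00 | 15 |
| violet | 6.00 | 20 |
| violet | 8.00 | 27 |
| violet | 10.0 | 33 |

(readings scatter by 1.5 percentage points)

- in the second phase: salt in the second phase, spent salt in the second phase; everything else is in the first
- charges count per volume of the first phase; a concentration in a rate is the amount of a species over the volume of its own phase; every rate counts per litre of the first phase
- steps under discussion: spent carrier + salt in the second phase <-> fresh carrier + spent salt in the second phase; 2 spent carrier <-> resting dimer; starting material + fresh carrier -> product + spent carrier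
- the earlier runs hold the two phases in the same ratio of volumes as the flask asked about
- no earlier run changes the charge of salt in the second phase; that part of a forecast is a guess

1. factor on the rate of making product when 30 % of the starting material are converted if salt in the second phase is charged twice over
2. factor on the rate when 30 % of the starting material are converted if spent carrier is charged at 80 mM instead

Something looks wrong at first. The violet run holds 1.55 times the spent carrier of the grey run, yet after 10.0 min it shows 1.27 times the product.

Work with the fraction left, not the fraction made: take the logarithm of one over the fraction of starting material left and divide by the time. This gives 0.0301 min⁻¹ for grey and 0.0400 min⁻¹ for violet, a factor of 1.33. That is still short of the charge ratio, so, as read off these last readings, the rate follows the charge to a power of 0.651, less than 1 and more than 0.5 . Such a power is what you expect if part of the carrier lies in a resting state, which here would be the resting dimer. With a scatter of 1.5 percentage points on each reading, this power is loosely held.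

Scaled to 14 mM, I estimate the flask's fraction-left constant at 0.0239 min⁻¹. At 80 mM the same constant becomes 0.0742 min⁻¹, so I reckon a factor of 3.10.

Both runs charge the same salt, so they cannot test a change of that charge. At 30 % conversion, [salt] counted per volume of the first phase is about 0.130 M, or about 0.320 M with the double charge. If the rate simply followed [salt], my guess would be a factor of 2.46.

The forecast gives 2.2 for doubled salt and 3 for 80 mM, and says of its salt figure: “That estimate is a guess.”

The flask gives 2.15 for doubled salt and 2.69 for 80 mM. At 8.00 min, resting dimer holds 61.5 % of the catalyst in the flask.

    spent carrier + salt in the second phase ⇌ fresh carrier + spent salt in the second phase (K = 6.10, k = 0.0719 L mol⁻¹ s⁻¹)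
    2 spent carrier ⇌ resting dimer, settled at all times (K = 380 L mol⁻¹)
    starting material + fresh carrier → product + spent carrier (k = 0.216 L mol⁻¹ s⁻¹)

My estimate of 0.0239 min⁻¹ for the flask's fraction-left constant places 30 % conversion at 14.9 min, and the flask reaches it at 13.9 min.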